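## Structural features

- The target joins three arenes through two oxygen heterocycles. Ring A is a lariciresinol-type oxolane (O-1′; C-2′ 3-hydroxy-4-methoxyphenyl; C-3′ CH2OH; C-4′ arylmethyl; C-5′ H2). Ring C is a 2-aryl-3-(hydroxymethyl)-2,3-dihydrofuran fused to the central benzene ring B, which is also the arene of the C-4′ arylmethyl group (C-6 carries that CH2).
- Ring A holds three contiguous stereocentres (2′R,3′S,4′S; aryl/CH2OH trans, CH2OH/arylmethyl cis). Ring C holds two adjacent ones (2S,3R, trans). The CH2–arene spacer insulates the two clusters, so neither can relay to the other.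
- Ring B is 1,3,4,5-tetrasubstituted: C-3a (bonded to C-3) lies between C-7a (ring oxygen) and C-4 (OMe), and the CH2 sits at C-6, para to C-3a. This is a resorcinol pattern, not the pattern produced by phenolic 8–5′ coupling, and C-3a is the most hindered position for arene chemistry.
- Fragile groups: two free phenols, two primary alcohols, and two benzylic C–O bonds para to oxygen (C-2′–O-1′ and C-2–O-1). These bonds ionize in acid (epimerization, Friedel–Crafts closure of C-2′ onto the electron-rich ring B) and can be hydrogenolysed. C-3–H becomes acidic whenever C-3 carries a carbonyl group (β-elimination of the ring oxygen).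
- The real difficulty is the dihydrobenzofuran: the C–C bond at C-3a, the trans pair C-2/C-3 in the absolute sense, and its union with an enantiopure ring A half.
- Feature exploited: C-4(O), C-3a, C-7a(O) and C-6 of ring B are C-1, C-2, C-3 and C-5 of a 5-substituted cyclohexane-1,3-dione. Ring C is built on that dione by an oxidative radical (3+2) annulation that also joins the two halves, and ring B is aromatized afterwards.

## Logic of the disconnections

**25 ⇒ 24.** The two phenolic O–H bonds are traced back to O–CH2Ph bonds. Free phenols would not survive the one-electron oxidant of the key step or the O-methylation. The demand on the forward step is hydrogenolysis of two aryl benzyl ethers without cleavage of the benzylic C-2′–O and C-2–O ring bonds.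

**24 ⇒ 23.** The C-3 CH2OH is traced back to an acyl group bound to the nitrogen of 17. This puts a stereocontrolling element next to C-3 and lets the last carbon-based step be a hydride cleavage. The forward step must not enolize C-3.

**23 ⇒ 22 ⇒ 20.** The O–CH3 bond at C-4 is cut, then ring B is de-aromatized to the 4-oxo-4,5,6,7-tetrahydro level. This turns the tetrasubstituted arene into the vinylogous ester of a cyclohexane-1,3-dione, so its substitution pattern follows from dione symmetry. The extra sp3 centre C-6 needs no control because it is erased. The forward dehydrogenation must spare two benzylic ethers and avoid strong base (acidic C-3–H).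

**20 ⇒ 15 + 19 (key).** The bonds C-3–C-3a and O-1–C-2 are cut. This removes ring C, both of its stereocentres and the bond between the two halves in one operation, and leaves a dione with a single nucleophilic carbon and a cinnamoyl alkene. The forward step must bond the dione carbon to the alkene carbon remote from the aryl group, close the ring trans, and distinguish the alkene faces.

**19 ⇒ 16 + 17.** The N–acyl bond is cut; both parts are commercial.

**15 ⇒ 12 + 13.** The ring bonds C-4–C-5 and C-2–C-3 of the dione are cut (Michael addition, then Claisen closure via 14, then loss of the ester carbon). The dione becomes an enone plus a malonate. The forward step must tolerate the benzylic ether of ring A.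

**12 ⇒ 10 + 11.** The C=C bond is cut by cross-metathesis logic; this reduces the side chain of ring A to an allyl group.

**10 ⇒ 9 ⇒ 8.** The O-1′–C-2′ bond is cut to a benzylic carbinol, and the two CH2OH groups are traced back to a lactone. Closure through the benzylic cation sets C-2′ trans to C-3′ whatever the carbinol configuration, and a 3,4-trans lactone maps onto the 3′,4′-cis oxolane.

**8 ⇒ 6 + 7.** The C-2′–C-3′ bond is cut (aldol). The forward step must add anti to the allyl group of the lactone enolate.

**6 ⇒ 5 ⇒ 3 + 4, and 3 ⇒ 1 + 2.** The allyl CH2–CH bond is cut (homoconjugate opening of a cyclopropane), and the cyclopropane-fused lactone is cut to a malonate and an epoxide. The single bought stereocentre of 2 becomes C-4′ and relays C-3′ and then C-2′.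

## Other disconnections considered

**Alternative 1:** (the plan most would draw first). Ring B is bought as a 3,5-dioxygenated benzyl unit, ring A is made by lactone chemistry, and ring C is closed last by cutting C-2–C-3. The forward key step is an intramolecular dirhodium-carbenoid C–H insertion of the aryl diazoacetate A1 into the benzylic C–H of its ortho benzyl ether, giving the ester A2 after cis-to-trans epimerization.
- The acetate carbon must be installed at the position flanked by two oxygens on a ring that already carries the acid-sensitive ring A (directed metalation, homologation, diazo transfer on an advanced lignan).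
- The insertion is expected to favour the cis ester, so a base epimerization next to an aryloxy leaving group is needed.
- The key step does not join the halves. In the chosen plan the regiochemistry at C-3a comes from the dione and the union is the key step itself.

**Alternative 2:** Cut the C-6–CH2 bond. The forward key step is hydroboration of the 4′-methylidene oxolane A3 (from a palladium-catalysed trimethylenemethane (3+2) cycloaddition to the aryl aldehyde) and B-alkyl Suzuki coupling with the aryl bromide A4 under zerovalent palladium.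
- This is convergent, but A4 still contains the whole problem: the C-3a bond and both ring C stereocentres have to be made on a 6-bromo-4-methoxy arene by other means.
- C-4′ depends on the facial selectivity of a hydroboration.
- The step count is higher.

**Alternative 3:** Cut O-1–C-2 and C-2–C-3 in a (4+1) sense. The forward key step is addition of the benzylic sulfonium ylide from salt A6 to the ortho-quinone methide generated from the hydroxybenzyl alcohol A5, followed by ring closure.
- A5 again needs a carbon substituent between the two oxygens of ring B, introduced late on the ring A lignan.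
- Absolute control with a semi-stabilized benzyl ylide would rest on a chiral sulfide, a less secure element than a covalently bound auxiliary.
- A quinone methide with a β-silyloxy group can tautomerize to a styrene instead of being trapped.

Key step: step 10

Assumption: the sultam is taken to direct the radical addition with the usual C-α topicity of N-enoyl bornane-10,2-sultams; if the sense proved opposite, the antipodal (2R)-sultam, equally available, would be used with no other change.

## Route

Step 1
Reactants: 1 diethyl malonate; 2 (S)-epichlorohydrin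
Product: 3 ethyl (1R,5S)-2-oxo-3-oxabicyclo[3.1.0]hexane-1-carboxylate
Conditions: NaOEt, EtOH, 0 °C → reflux
Reagents that add atoms: none
Why: Malonate opens the epoxide at its CH2 end, the alkoxide re-closes onto the CH2Cl carbon, the malonate anion opens the new epoxide at the secondary carbon (3-exo-tet, inversion) and the alkoxide lactonizes; the stereocentre of 2 becomes C-5 of 3, a known chiral-pool entry to β-substituted γ-butyrolactones.

Step 2
Reactants: 3 ethyl (1R,5S)-2-oxo-3-oxabicyclo[3.1.0]hexane-1-carboxylate; 4 vinylmagnesium bromide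
Product: 5 ethyl (3R,4S)-2-oxo-4-(prop-2-en-1-yl)oxolane-3-carboxylate
Conditions: CuI (cat.), THF, −40 → −20 °C; aq. NH4Cl
Reagents that add atoms: none
Why: Homoconjugate addition of the vinyl cuprate to the doubly activated cyclopropane at its CH2 carbon gives the allyl side chain; C-4 is untouched and the labile C-3 settles trans.

Step 3
Reactants: 5 ethyl (3R,4S)-2-oxo-4-(prop-2-en-1-yl)oxolane-3-carboxylate
Product: 6 (4S)-4-(prop-2-en-1-yl)oxolan-2-one
Conditions: LiCl, H2O, DMSO, 140 °C
Reagents that add atoms: none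
Why: Krapcho dealkoxycarbonylation of the malonate-type lactone; the only remaining stereocentre is not enolizable.

Step 4
Reactants: 6 (4S)-4-(prop-2-en-1-yl)oxolan-2-one; 7 3-(benzyloxy)-4-methoxybenzaldehyde
Product: 8 (3R,4S)-3-{[3-(benzyloxy)-4-methoxyphenyl](hydroxy)methyl}-4-(prop-2-en-1-yl)oxolan-2-one (both carbinol epimers)
Conditions: LiN(iPr)2, THF, −78 °C; then 7, −78 °C; aq. NH4Cl
Reagents that add atoms: none
Why: Aldol addition of the lactone lithium enolate; the aldehyde enters anti to the C-4 allyl group and gives the 3,4-trans lactone, and the carbinol mixture converges in step 6.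

Step 5
Reactants: 8 (3R,4S)-3-{[3-(benzyloxy)-4-methoxyphenyl](hydroxy)methyl}-4-(prop-2-en-1-yl)oxolan-2-one
Product: 9 (2S,3S)-2-{[3-(benzyloxy)-4-methoxyphenyl](hydroxy)methyl}-3-(prop-2-en-1-yl)butane-1,4-diol (both carbinol epimers)
Conditions: LiAlH4, THF, 0 °C → rt
Reagents that add atoms: none
Why: Hydride reduction of the lactone to the 1,4-diol; no stereocentre is touched and the alkene is inert.

Step 6
Reactants: 9 (2S,3S)-2-{[3-(benzyloxy)-4-methoxyphenyl](hydroxy)methyl}-3-(prop-2-en-1-yl)butane-1,4-diol
Product: 10 [(2R,3S,4S)-2-[3-(benzyloxy)-4-methoxyphenyl]-4-(prop-2-en-1-yl)oxolan-3-yl]methanol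
Conditions: p-TsOH·H2O (cat.), CH2Cl2, 0 °C → rt
Reagents that add atoms: none
Why: Acid ionizes either carbinol epimer to the same para-methoxybenzyl cation, which the primary hydroxyl on the allyl-bearing carbon captures in a 5-exo-trig closure (the other hydroxyl could only form an oxetane); the aryl group settles trans to the C-3 CH2OH (kinetic preference, and thermodynamic because ionization is reversible), as in lariciresinol-type syntheses, and the trans lactone becomes the 3,4-cis pair.

Step 7
Reactants: 10 [(2R,3S,4S)-2-[3-(benzyloxy)-4-methoxyphenyl]-4-(prop-2-en-1-yl)oxolan-3-yl]methanol; 11 but-3-en-2-one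
Product: 12 (3E)-5-[(3S,4S,5R)-5-[3-(benzyloxy)-4-methoxyphenyl]-4-(hydroxymethyl)oxolan-3-yl]pent-3-en-2-one
Conditions: 11 (5 equiv), second-generation Hoveyda–Grubbs catalyst RuCl2(H2IMes)(=CH-C6H4-2-OiPr) (5 mol%), CH2Cl2, 40 °C
Reagents that add atoms: none
Why: Olefin cross-metathesis of a terminal alkene with an enone partner gives the (E)-enone and ethene; the free hydroxyl is tolerated.

Step 8
Reactants: 12 (3E)-5-[(3S,4S,5R)-5-[3-(benzyloxy)-4-methoxyphenyl]-4-(hydroxymethyl)oxolan-3-yl]pent-3-en-2-one; 13 dimethyl malonate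
Product: 15 5-{[(3S,4S,5R)-5-[3-(benzyloxy)-4-methoxyphenyl]-4-(hydroxymethyl)oxolan-3-yl]methyl}cyclohexane-1,3-dione, via cyclic keto ester 14 (not isolated)
Conditions: NaOMe, MeOH, reflux; then aq. NaOH, reflux; then HCl to pH 3, 60 °C
Reagents that add atoms: none
Why: Michael addition of the malonate anion, Claisen closure of the methyl ketone enolate onto a malonate ester, then saponification and decarboxylation of the vinylogous β-keto acid: the classical synthesis of 5-substituted cyclohexane-1,3-diones. Any tetrahydropyran formed by reversible oxa-Michael addition of the free hydroxyl re-opens under methoxide and is drained by the Claisen step; C-5 of the dione is not a stereocentre.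

Step 9
Reactants: 16 (2E)-3-[4-(benzyloxy)-3-methoxyphenyl]prop-2-enoic acid; 17 (2S)-bornane-10,2-sultam
Product: 19 N-{(2E)-3-[4-(benzyloxy)-3-methoxyphenyl]prop-2-enoyl}-(2S)-bornane-10,2-sultam, via acid chloride 18 (not isolated)
Conditions: 16, (COCl)2, DMF (cat.), CH2Cl2, 0 °C → rt, evaporate; 17, NaH, toluene, 0 °C → rt
Reagents that add atoms: none
Why: N-Acylation of the sodium salt of the sultam by the acid chloride, the standard preparation of N-enoyl sultams; the (E)-geometry is retained.

Step 10
Reactants: 15 5-{[(3S,4S,5R)-5-[3-(benzyloxy)-4-methoxyphenyl]-4-(hydroxymethyl)oxolan-3-yl]methyl}cyclohexane-1,3-dione; 19 N-{(2E)-3-[4-(benzyloxy)-3-methoxyphenyl]prop-2-enoyl}-(2S)-bornane-10,2-sultam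
Product: 20 N-{[(2S,3S)-2-[4-(benzyloxy)-3-methoxyphenyl]-6-{[(3S,4S,5R)-5-[3-(benzyloxy)-4-methoxyphenyl]-4-(hydroxymethyl)oxolan-3-yl]methyl}-4-oxo-2,3,4,5,6,7-hexahydro-1-benzofuran-3-yl]carbonyl}-(2S)-bornane-10,2-sultam (C-6 epimers)
Conditions: Mn(OAc)3·2H2O (2.2 equiv), 19 (1.5 equiv), AcOH, 60 °C, argon
Reagents that add atoms: none
Why: This is the oxidative radical (3+2) annulation of a 1,3-dione with a cinnamoyl alkene mediated by trivalent manganese, a known route to trans-2-aryl-3-acyl-2,3-dihydrofurans, including with bornanesultam cinnamides. Mn(OAc)3 converts the enol of 15 into its manganese enolate and oxidizes it to the C-2 radical, the only carbon radical the dione can form, so the C–C bond is made at the future C-3a between the two oxygens with no arene regiochemistry to solve. This electrophilic radical adds to C-α of 19, which leaves the new radical on the benzylic carbon stabilized by the para-benzyloxyaryl group and so places aryl on C-2 and acyl on C-3. A second equivalent of Mn(OAc)3 oxidizes the benzylic radical to the para-alkoxybenzyl cation, and the enol oxygen closes ring C in a 5-exo-trig sense on the quinone-methide form of that cation. C-3 is set in the radical addition by the auxiliary (in the s-cis enoyl conformer with C=O anti to the S–N bond the (2S)-sultam shields the C-α re face, so si attack gives 3S); C-2 is set in the ring closure, trans to the bulky acyl sultam (kinetic and thermodynamic preference, reinforced because C-2–O ionization is reversible), giving 2S. C-6 forms as an epimeric mixture that is erased in step 11. The step must oxidize the dione selectively in the presence of two electron-rich arenes and two benzylic ethers, which the mild oxidant and the high enol content of 15 secure, and 20 has no enolizable dicarbonyl C–H left to be oxidized further. Any primary acetate formed from the free hydroxyl in warm AcOH is cleaved in step 13.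

Step 11
Reactants: 20 N-{[(2S,3S)-2-[4-(benzyloxy)-3-methoxyphenyl]-6-{[(3S,4S,5R)-5-[3-(benzyloxy)-4-methoxyphenyl]-4-(hydroxymethyl)oxolan-3-yl]methyl}-4-oxo-2,3,4,5,6,7-hexahydro-1-benzofuran-3-yl]carbonyl}-(2S)-bornane-10,2-sultam
Product: 22 N-{[(2S,3S)-2-[4-(benzyloxy)-3-methoxyphenyl]-6-{[(3S,4S,5R)-5-[3-(benzyloxy)-4-methoxyphenyl]-4-(hydroxymethyl)oxolan-3-yl]methyl}-4-hydroxy-2,3-dihydro-1-benzofuran-3-yl]carbonyl}-(2S)-bornane-10,2-sultam, via 5-bromo ketone 21 (not isolated)
Conditions: CuBr2 (2.1 equiv), EtOAc–CHCl3, reflux; filter, evaporate; LiBr, Li2CO3, DMF, 100 °C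
Reagents that add atoms: none
Why: α-Bromination of the vinylogous ester through its enol (at C-5, or at C-7 through the extended enol, both leading to the same arene), then dehydrobromination and tautomerization of the cyclohexadienone to the phenol, the known passage from 6,7-dihydrobenzofuran-4(5H)-ones to 4-hydroxybenzofurans. The C-6 epimers converge, and the weak carbonate base avoids enolization at C-3 and β-elimination of the ring oxygen.

Step 12
Reactants: 22 N-{[(2S,3S)-2-[4-(benzyloxy)-3-methoxyphenyl]-6-{[(3S,4S,5R)-5-[3-(benzyloxy)-4-methoxyphenyl]-4-(hydroxymethyl)oxolan-3-yl]methyl}-4-hydroxy-2,3-dihydro-1-benzofuran-3-yl]carbonyl}-(2S)-bornane-10,2-sultam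
Product: 23 N-{[(2S,3S)-2-[4-(benzyloxy)-3-methoxyphenyl]-6-{[(3S,4S,5R)-5-[3-(benzyloxy)-4-methoxyphenyl]-4-(hydroxymethyl)oxolan-3-yl]methyl}-4-methoxy-2,3-dihydro-1-benzofuran-3-yl]carbonyl}-(2S)-bornane-10,2-sultam
Conditions: MeI, K2CO3, acetone, rt
Reagents that add atoms: iodomethane, CI
Why: Williamson methylation of the only phenol; the primary alcohol is not deprotonated by K2CO3, and the trans arrangement at C-2/C-3 is the thermodynamic one.

Step 13
Reactants: 23 N-{[(2S,3S)-2-[4-(benzyloxy)-3-methoxyphenyl]-6-{[(3S,4S,5R)-5-[3-(benzyloxy)-4-methoxyphenyl]-4-(hydroxymethyl)oxolan-3-yl]methyl}-4-methoxy-2,3-dihydro-1-benzofuran-3-yl]carbonyl}-(2S)-bornane-10,2-sultam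
Product: 24 [(2S,3R)-2-[4-(benzyloxy)-3-methoxyphenyl]-6-{[(3S,4S,5R)-5-[3-(benzyloxy)-4-methoxyphenyl]-4-(hydroxymethyl)oxolan-3-yl]methyl}-4-methoxy-2,3-dihydro-1-benzofuran-3-yl]methanol
Conditions: LiAlH4, THF, 0 °C
Reagents that add atoms: none
Why: Reductive cleavage of the N-acyl sultam to the primary alcohol with release of the auxiliary, the standard removal of this auxiliary; C-3 keeps its configuration (its descriptor changes from S to R only through the priority change) and any acetate from step 10 is removed.

Step 14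
Reactants: 24 [(2S,3R)-2-[4-(benzyloxy)-3-methoxyphenyl]-6-{[(3S,4S,5R)-5-[3-(benzyloxy)-4-methoxyphenyl]-4-(hydroxymethyl)oxolan-3-yl]methyl}-4-methoxy-2,3-dihydro-1-benzofuran-3-yl]methanol
Product: 25 [(2S,3R)-2-(4-hydroxy-3-methoxyphenyl)-6-{[(3S,4S,5R)-5-(3-hydroxy-4-methoxyphenyl)-4-(hydroxymethyl)oxolan-3-yl]methyl}-4-methoxy-2,3-dihydro-1-benzofuran-3-yl]methanol (CNP0242386.1)
Conditions: H2 (1 atm), Pd/C (10 wt% Pd), EtOAc, rt, stopped at full conversion
Reagents that add atoms: none
Why: Hydrogenolysis of the two primary aryl benzyl ethers, which should be cleaved much faster than the secondary benzylic C–O bonds of rings A and C; no stereocentre is involved.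

## Compound list

1 | diethyl malonate | CCOC(=O)CC(=O)OCC | starting material
2 | (S)-epichlorohydrin | ClC[C@@H]1CO1 | starting material
3 | ethyl (1R,5S)-2-oxo-3-oxabicyclo[3.1.0]hexane-1-carboxylate | CCOC(=O)[C@@]12C[C@@H]1COC2=O | intermediate
4 | vinylmagnesium bromide | C=C[Mg]Br | starting material
5 | ethyl (3R,4S)-2-oxo-4-(prop-2-en-1-yl)oxolane-3-carboxylate (trans; C-3 labile) | C=CC[C@@H]1COC(=O)[C@H]1C(=O)OCC | intermediate
6 | (4S)-4-(prop-2-en-1-yl)oxolan-2-one | C=CC[C@@H]1COC(=O)C1 | intermediate
7 | 3-(benzyloxy)-4-methoxybenzaldehyde | O=Cc1ccc(OC)c(OCc2ccccc2)c1 | starting material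
8 | (3R,4S)-3-{[3-(benzyloxy)-4-methoxyphenyl](hydroxy)methyl}-4-(prop-2-en-1-yl)oxolan-2-one, both carbinol epimers | C=CC[C@@H]1COC(=O)[C@H]1C(O)c1ccc(OC)c(OCc2ccccc2)c1 | intermediate
9 | (2S,3S)-2-{[3-(benzyloxy)-4-methoxyphenyl](hydroxy)methyl}-3-(prop-2-en-1-yl)butane-1,4-diol, both carbinol epimers | C=CC[C@H](CO)[C@@H](CO)C(O)c1ccc(OC)c(OCc2ccccc2)c1 | intermediate
10 | [(2R,3S,4S)-2-[3-(benzyloxy)-4-methoxyphenyl]-4-(prop-2-en-1-yl)oxolan-3-yl]methanol | COc1ccc([C@@H]2OC[C@@H](CC=C)[C@H]2CO)cc1OCc1ccccc1 | intermediate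
11 | but-3-en-2-one (methyl vinyl ketone) | CC(=O)C=C | starting material
12 | (3E)-5-[(3S,4S,5R)-5-[3-(benzyloxy)-4-methoxyphenyl]-4-(hydroxymethyl)oxolan-3-yl]pent-3-en-2-one | COc1ccc([C@@H]2OC[C@@H](C/C=C/C(C)=O)[C@H]2CO)cc1OCc1ccccc1 | intermediate
13 | dimethyl malonate | COC(=O)CC(=O)OC | starting material
14 | methyl 6-{[(3S,4S,5R)-5-[3-(benzyloxy)-4-methoxyphenyl]-4-(hydroxymethyl)oxolan-3-yl]methyl}-2,4-dioxocyclohexane-1-carboxylate (ring stereoisomers and enol forms; not isolated) | COc1ccc([C@@H]2OC[C@@H](CC3CC(=O)CC(=O)C3C(=O)OC)[C@H]2CO)cc1OCc1ccccc1 | intermediate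
15 | 5-{[(3S,4S,5R)-5-[3-(benzyloxy)-4-methoxyphenyl]-4-(hydroxymethyl)oxolan-3-yl]methyl}cyclohexane-1,3-dione | COc1ccc([C@@H]2OC[C@@H](CC3CC(=O)CC(=O)C3)[C@H]2CO)cc1OCc1ccccc1 | intermediate
16 | (2E)-3-[4-(benzyloxy)-3-methoxyphenyl]prop-2-enoic acid | COc1cc(/C=C/C(=O)O)ccc1OCc1ccccc1 | starting material
17 | (2S)-bornane-10,2-sultam, (1R)-(+)-2,10-camphorsultam | CC1(C)[C@H]2CC[C@@]13CS(=O)(=O)N[C@H]3C2 | starting material
18 | (2E)-3-[4-(benzyloxy)-3-methoxyphenyl]prop-2-enoyl chloride (not isolated) | COc1cc(/C=C/C(=O)Cl)ccc1OCc1ccccc1 | intermediate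
19 | N-{(2E)-3-[4-(benzyloxy)-3-methoxyphenyl]prop-2-enoyl}-(2S)-bornane-10,2-sultam | CC1(C)[C@H]2CC[C@@]13CS(=O)(=O)N(C(=O)/C=C/c4ccc(OCc5ccccc5)c(OC)c4)[C@H]3C2 | intermediate
20 | N-acyl sultam of the (2S,3S)-2-aryl-4-oxo-2,3,4,5,6,7-hexahydro-1-benzofuran-3-carboxylic acid carrying the ring A unit at C-6 (C-6 epimers) | CC1(C)[C@H]2CC[C@@]13CS(=O)(=O)N(C(=O)[C@H]4C5=C(O[C@@H]4c6ccc(OCc7ccccc7)c(OC)c6)CC(C[C@@H]6CO[C@@H](c7ccc(OC)c(OCc8ccccc8)c7)[C@@H]6CO)CC5=O)[C@H]3C2 | intermediate
21 | 5-bromo derivative of 20 (stereoisomers at C-5 and C-6; not isolated) | CC1(C)[C@H]2CC[C@@]13CS(=O)(=O)N(C(=O)[C@H]4C5=C(O[C@@H]4c6ccc(OCc7ccccc7)c(OC)c6)CC(C[C@@H]6CO[C@@H](c7ccc(OC)c(OCc8ccccc8)c7)[C@@H]6CO)C(Br)C5=O)[C@H]3C2 | intermediate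
22 | N-acyl sultam of the (2S,3S)-2-aryl-4-hydroxy-2,3-dihydro-1-benzofuran-3-carboxylic acid carrying the ring A unit at C-6 | CC1(C)[C@H]2CC[C@@]13CS(=O)(=O)N(C(=O)[C@H]4c5c(O)cc(C[C@@H]6CO[C@@H](c7ccc(OC)c(OCc8ccccc8)c7)[C@@H]6CO)cc5O[C@@H]4c4ccc(OCc5ccccc5)c(OC)c4)[C@H]3C2 | intermediate
23 | 4-O-methyl ether of 22 | CC1(C)[C@H]2CC[C@@]13CS(=O)(=O)N(C(=O)[C@H]4c5c(OC)cc(C[C@@H]6CO[C@@H](c7ccc(OC)c(OCc8ccccc8)c7)[C@@H]6CO)cc5O[C@@H]4c4ccc(OCc5ccccc5)c(OC)c4)[C@H]3C2 | intermediate
24 | [(2S,3R)-2-[4-(benzyloxy)-3-methoxyphenyl]-6-{[(3S,4S,5R)-5-[3-(benzyloxy)-4-methoxyphenyl]-4-(hydroxymethyl)oxolan-3-yl]methyl}-4-methoxy-2,3-dihydro-1-benzofuran-3-yl]methanol | COc1ccc([C@@H]2OC[C@@H](Cc3cc(OC)c4c(c3)O[C@H](c3ccc(OCc5ccccc5)c(OC)c3)[C@H]4CO)[C@H]2CO)cc1OCc1ccccc1 | intermediate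
25 | [(2S,3R)-2-(4-hydroxy-3-methoxyphenyl)-6-{[(3S,4S,5R)-5-(3-hydroxy-4-methoxyphenyl)-4-(hydroxymethyl)oxolan-3-yl]methyl}-4-methoxy-2,3-dihydro-1-benzofuran-3-yl]methanol | COc1ccc([C@@H]2OC[C@@H](Cc3cc(OC)c4c(c3)O[C@H](c3ccc(O)c(OC)c3)[C@H]4CO)[C@H]2CO)cc1O | target

## Step count and least certain steps

Total: 14 steps. Longest linear sequence: 13 steps (steps 1–8, then 10–14); step 9 prepares the second fragment.

**Step 10 (key step).**
- Most likely to go wrong: the stoichiometric oxidant is consumed by self-coupling and over-oxidation of the valuable dione before its radical is captured by the only moderately nucleophilic, acyl-substituted alkene, so the union stalls at low conversion. A lesser concern is incomplete facial discrimination by the auxiliary; the diastereomers stay bound to the sultam and should be separable after step 11.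
- Fallback (from 15, returning at 20): generate the dione-centred reactive species without an external oxidant. PhI(OAc)2 and KOH in MeOH at 0 °C convert 15 into its phenyliodonium ylide F1. F1 and 19 with Rh2(OAc)4 (cat.) in CH2Cl2, or under blue light, undergo the known formal (3+2) cycloaddition of dione iodonium ylides with alkenes, losing iodobenzene, to give 20.

**Step 11.**
- Most likely to go wrong: slow enolization of the vinylogous ester lets CuBr2 brominate the alkoxy-substituted arenes instead, and the HBr released reversibly opens the benzylic ethers.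
- Fallback (from 20, returning at 24): remove the acidic C-3–H first so that kinetic enolate chemistry can be used. LiBH4 in THF–MeOH at 0 °C cleaves the acyl sultam reductively while the vinylogous ester survives, giving the keto diol F2. LiN(iPr)2 (3.2 equiv) in THF at −78 °C followed by PhSeBr gives the C-5 selenide F3. H2O2 and pyridine in CH2Cl2 (0 °C → rt) give the phenol diol F4 by selenoxide syn-elimination and tautomerization. MeI and K2CO3 in acetone methylate the phenol only and give 24.

**Step 8.**
- Most likely to go wrong: the warm acidic decarboxylation ionizes the benzylic C-2′–O bond of ring A (elimination or scrambling), and the free hydroxyl diverts material by oxa-Michael addition if the malonate addition is slow.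
- Fallback (from 12, returning at 15): unmask under neutral conditions. Diallyl malonate and NaH in THF at reflux give the allyl keto ester F5. Pd(PPh3)4 (zerovalent palladium) and morpholine in THF at rt remove the allyl group, and the keto acid decarboxylates at once to 15.

**Step 14.**
- Most likely to go wrong: hydrogenolysis continues past the benzyl ethers into the benzylic C-2′–O and C-2–O ring bonds.
- Fallback (from 24, returning at 25): non-reductive debenzylation with BCl3 and pentamethylbenzene (cation scavenger) in CH2Cl2 at −78 °C, quenched cold, gives 25 directly. No new numbered compound is involved.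

## Further compounds

F1 | step 10 | 5-{[(3S,4S,5R)-5-[3-(benzyloxy)-4-methoxyphenyl]-4-(hydroxymethyl)oxolan-3-yl]methyl}-2-(phenyliodonio)cyclohexane-1,3-dion-2-ide | COc1ccc([C@@H]2OC[C@@H](CC3CC(=O)[C-]([I+]c4ccccc4)C(=O)C3)[C@H]2CO)cc1OCc1ccccc1
F2 | step 11 | (2S,3R)-2-[4-(benzyloxy)-3-methoxyphenyl]-3-(hydroxymethyl)-6-{[(3S,4S,5R)-5-[3-(benzyloxy)-4-methoxyphenyl]-4-(hydroxymethyl)oxolan-3-yl]methyl}-3,5,6,7-tetrahydro-1-benzofuran-4(2H)-one (C-6 epimers) | COc1ccc([C@@H]2OC[C@@H](CC3CC(=O)C4=C(C3)O[C@H](c3ccc(OCc5ccccc5)c(OC)c3)[C@H]4CO)[C@H]2CO)cc1OCc1ccccc1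
F3 | step 11 | 5-(phenylselanyl) derivative of F2 (stereoisomers at C-5 and C-6) | COc1ccc([C@@H]2OC[C@@H](CC3C([Se]c6ccccc6)C(=O)C4=C(C3)O[C@H](c3ccc(OCc5ccccc5)c(OC)c3)[C@H]4CO)[C@H]2CO)cc1OCc1ccccc1
F4 | step 11 | (2S,3R)-2-[4-(benzyloxy)-3-methoxyphenyl]-3-(hydroxymethyl)-6-{[(3S,4S,5R)-5-[3-(benzyloxy)-4-methoxyphenyl]-4-(hydroxymethyl)oxolan-3-yl]methyl}-2,3-dihydro-1-benzofuran-4-ol | COc1ccc([C@@H]2OC[C@@H](Cc3cc(O)c4c(c3)O[C@H](c3ccc(OCc5ccccc5)c(OC)c3)[C@H]4CO)[C@H]2CO)cc1OCc1ccccc1
F5 | step 8 | prop-2-en-1-yl 6-{[(3S,4S,5R)-5-[3-(benzyloxy)-4-methoxyphenyl]-4-(hydroxymethyl)oxolan-3-yl]methyl}-2,4-dioxocyclohexane-1-carboxylate (ring stereoisomers) | COc1ccc([C@@H]2OC[C@@H](CC3CC(=O)CC(=O)C3C(=O)OCC=C)[C@H]2CO)cc1OCc1ccccc1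
F0 | step 14 | none | none
A1 | alternative 1 | methyl 2-diazo-2-[2-{[4-(benzyloxy)-3-methoxyphenyl]methoxy}-6-methoxy-4-{[(3S,4S,5R)-5-[3-(benzyloxy)-4-methoxyphenyl]-4-[(benzyloxy)methyl]oxolan-3-yl]methyl}phenyl]acetate | COC(=O)C(=[N+]=[N-])c1c(OC)cc(C[C@@H]2CO[C@@H](c3ccc(OC)c(OCc4ccccc4)c3)[C@@H]2COCc2ccccc2)cc1OCc1ccc(OCc2ccccc2)c(OC)c1
A2 | alternative 1 | methyl (2S,3S)-2-[4-(benzyloxy)-3-methoxyphenyl]-4-methoxy-6-{[(3S,4S,5R)-5-[3-(benzyloxy)-4-methoxyphenyl]-4-[(benzyloxy)methyl]oxolan-3-yl]methyl}-2,3-dihydro-1-benzofuran-3-carboxylate | COC(=O)[C@H]1c2c(OC)cc(C[C@@H]3CO[C@@H](c4ccc(OC)c(OCc5ccccc5)c4)[C@@H]3COCc3ccccc3)cc2O[C@@H]1c1ccc(OCc2ccccc2)c(OC)c1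
A3 | alternative 2 | methyl (2R,3R)-2-[3-(benzyloxy)-4-methoxyphenyl]-4-methylideneoxolane-3-carboxylate | COc1ccc([C@@H]2OCC(=C)[C@H]2C(=O)OC)cc1OCc1ccccc1
A4 | alternative 2 | [(2S,3R)-2-[4-(benzyloxy)-3-methoxyphenyl]-6-bromo-4-methoxy-2,3-dihydro-1-benzofuran-3-yl]methanol | Brc1cc(OC)c2c(c1)O[C@H](c1ccc(OCc3ccccc3)c(OC)c1)[C@H]2CO
A5 | alternative 3 | 2-{2-[(tert-butyldimethylsilyl)oxy]-1-hydroxyethyl}-3-methoxy-5-{[(3S,4S,5R)-5-[3-(benzyloxy)-4-methoxyphenyl]-4-[(benzyloxy)methyl]oxolan-3-yl]methyl}phenol (carbinol epimers) | COc1cc(C[C@@H]2CO[C@@H](c3ccc(OC)c(OCc4ccccc4)c3)[C@@H]2COCc2ccccc2)cc(O)c1C(O)CO[Si](C)(C)C(C)(C)C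
A6 | alternative 3 | 1-{[4-(benzyloxy)-3-methoxyphenyl]methyl}thiolan-1-ium bromide | COc1cc(C[S+]2CCCC2)ccc1OCc1ccccc1.[Br-]
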